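The route rests on cutting the C2–C3 bond of ring C. In the target, C2 is a single CH2 unit held only by O1 and by C3, a tertiary alcohol carbon that neighbours the C4 carbonyl. An OCH3 group on ring A next to an aryl 1,2-dione contains exactly these atoms. One photochemical operation (hydrogen shift from OCH3 to the C3 carbonyl oxygen, then biradical coupling) therefore forms C2–C3, closes ring C and creates the only stereocentre. The precursor is an unsymmetrical benzil: ring A bears OCH3 ortho and a silyloxy group para to the dione; ring B bears two (1S)-camphanate esters as hydrogen-inert, separable chiral handles. Both prenyl groups follow at C6 and C8.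

Key step: step 7

Remark on numbering and configuration: chromanone numbering is used (ring C: O1, C2, C3, C4, C4a, C8a; ring A: C4a–C8a; ring B primed), and C3 of the target is R.

Remark on the auxiliary: a chiral acyl group that carries an O-methyl group (a Mosher ester, for example) would add a second set of C–H bonds next to oxygen as a possible hydrogen donor. (1S)-Camphanate has none, and it is placed on both ring B oxygens so that O2' and O4' never have to be told apart.

Remark on stereocontrol: the sense and size of any facial bias by the camphanates cannot be predicted. The route is written for the 3R epimer and needs only that the two C3 epimers, which are diastereomers, can be separated.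

Step 1
Reactants: 1 4-bromo-3-methoxyphenol
Product: 2 (4-bromo-3-methoxyphenoxy)triisopropylsilane
Conditions: TIPSCl, imidazole, DMF, rt
Reagents that add atoms: triisopropylsilyl chloride, CC(C)[Si](Cl)(C(C)C)C(C)C
Why: Imidazole-promoted silylation of a phenol (silyl ether formation); the triisopropylsilyl group is chosen because its aryl ether should resist the carbonate/methanol of step 3 and has no C–H bond next to oxygen.

Step 2
Reactants: 2 (4-bromo-3-methoxyphenoxy)triisopropylsilane; 3 trimethylsilylacetylene
Product: 4 {[2-methoxy-4-(triisopropylsilyloxy)phenyl]ethynyl}trimethylsilane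
Conditions: Pd(PhCN)2Cl2 (3 mol%), [HP(t-Bu)3]BF4 (6 mol%), CuI (2 mol%), i-Pr2NH, 1,4-dioxane, rt
Reagents that add atoms: none
Why: Sonogashira coupling; the bulky, electron-rich tri-tert-butylphosphine ligand lets the electron-rich aryl bromide undergo oxidative addition at room temperature, and the silyl ether is inert to the amine.

Step 3
Reactants: 4 {[2-methoxy-4-(triisopropylsilyloxy)phenyl]ethynyl}trimethylsilane
Product: 5 (4-ethynyl-3-methoxyphenoxy)triisopropylsilane
Conditions: K2CO3 (0.2 equiv), MeOH/THF, 0 °C
Reagents that add atoms: none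
Why: Base-catalysed methanolysis of the alkynyl C–Si bond (protodesilylation of a silylalkyne) is far faster than attack at the hindered aryl O–Si(i-Pr)3 bond.

Step 4
Reactants: 6 4-bromoresorcinol; 7 (1S)-(−)-camphanic chloride (2.2 equiv)
Product: 8 4-bromo-1,3-phenylene bis[(1S)-camphanate]
Conditions: Et3N, DMAP (cat.), CH2Cl2, 0 °C to rt
Reagents that add atoms: none
Why: DMAP-catalysed acylation of both phenols by an acid chloride (nucleophilic catalysis); the stereocentres of the camphanoyl group are bridgehead carbons that cannot epimerise.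

Step 5
Reactants: 5 (4-ethynyl-3-methoxyphenoxy)triisopropylsilane; 8 4-bromo-1,3-phenylene bis[(1S)-camphanate]
Product: 9 4-{[2-methoxy-4-(triisopropylsilyloxy)phenyl]ethynyl}-1,3-phenylene bis[(1S)-camphanate]
Conditions: Pd(PhCN)2Cl2 (3 mol%), [HP(t-Bu)3]BF4 (6 mol%), CuI (2 mol%), i-Pr2NH, 1,4-dioxane, rt
Reagents that add atoms: none
Why: Sonogashira coupling; the bis(acyloxy) bromide is the better partner for oxidative addition, and room temperature with a hindered secondary amine should leave the hindered aryl esters intact so that no phenoxide can cyclise onto the alkyne.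

Step 6
Reactants: 9 4-{[2-methoxy-4-(triisopropylsilyloxy)phenyl]ethynyl}-1,3-phenylene bis[(1S)-camphanate]
Product: 10 1-[2-methoxy-4-(triisopropylsilyloxy)phenyl]-2-{2,4-bis[(1S)-camphanoyloxy]phenyl}ethane-1,2-dione
Conditions: KMnO4, NaHCO3, MgSO4, acetone/H2O, rt
Reagents that add atoms: potassium permanganate, [K+].[O-][Mn](=O)(=O)=O
Why: Buffered permanganate oxidation of a diarylalkyne to the 1,2-dione; the neutral medium spares silyl ether and esters, and no π-acid is present that could provoke attack of the methoxy or ester oxygen on the alkyne.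

Step 7
Reactants: 10 1-[2-methoxy-4-(triisopropylsilyloxy)phenyl]-2-{2,4-bis[(1S)-camphanoyloxy]phenyl}ethane-1,2-dione
Product: 12 (3R)-3-{2,4-bis[(1S)-camphanoyloxy]phenyl}-3-hydroxy-7-(triisopropylsilyloxy)chroman-4-one, via triplet 1,6-biradical 11 (not isolated)
Conditions: hν (427 nm LEDs), degassed MeCN (5 mM), 0 °C; then silica gel chromatography to separate the C3 epimers
Reagents that add atoms: none
Why: Proposed new method: blue light populates the n,π* state of the dione and, after intersystem crossing, the oxygen on C3 pulls a hydrogen atom from the ring A OCH3 group (1,7-shift, eight-membered cyclic transition state), which leaves the triplet 1,6-biradical 11 (hydroxy-substituted benzylic radical at C3, aryloxymethyl radical at C2) that couples after spin inversion. The closest known reaction type is the Norrish–Yang photocyclisation of 1-(2-alkoxyaryl)-1,2-diones to racemic 3-hydroxychroman-4-ones; steering of the new centre by a chiral ester on ring B has not been shown. Ring C (O1, C2, C3, C4, C4a, C8a) closes as a six-membered ring by radical–radical combination of the 1,6-biradical, which forms C2–C3. The C3 stereocentre arises in this coupling, and the only element able to tell the two faces of the planar C3 radical apart is the (1S)-camphanate on O2', held next to C3 on the twisted ring B; a preference for the 3R epimer is hoped for but cannot be predicted, so the step is required only to give two epimers that are diastereomers and separable on silica. Six- instead of five-membered closure requires that the C3 oxygen and not the C4 oxygen takes the hydrogen, which the substrate favours because the C4 carbonyl is deactivated by the para-silyloxy and ortho-methoxy donors and turns away from the methoxy oxygen, placing the C3 oxygen over the OCH3 group. Site selectivity of hydrogen transfer is secured because the methoxy group holds the only C–H bonds next to oxygen (silyl ether and camphanates have none), and light above 400 nm excites neither the aryl esters nor the product ketone.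

Step 8
Reactants: 12 (3R)-3-{2,4-bis[(1S)-camphanoyloxy]phenyl}-3-hydroxy-7-(triisopropylsilyloxy)chroman-4-one
Product: 13 (3R)-3-{2,4-bis[(1S)-camphanoyloxy]phenyl}-3,7-dihydroxychroman-4-one
Conditions: HF·pyridine, THF, 0 °C to rt
Reagents that add atoms: none
Why: Fluoride-driven cleavage of the aryl O–Si bond under non-basic conditions, so that the aryl camphanates stay in place and no acyl shift from O2' to the C3 hydroxyl is triggered.

Step 9
Reactants: 13 (3R)-3-{2,4-bis[(1S)-camphanoyloxy]phenyl}-3,7-dihydroxychroman-4-one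
Product: 14 (3R)-3-{2,4-bis[(1S)-camphanoyloxy]phenyl}-3,7-dihydroxy-6,8-diiodochroman-4-one
Conditions: NIS (2.2 equiv), DMF, 0 °C to rt, dark
Reagents that add atoms: N-iodosuccinimide, O=C1CCC(=O)N1I
Why: Electrophilic aromatic iodination; C6 and C8 are ortho to the free 7-OH and para or ortho to O1, whereas C5 is unactivated and ring B is deactivated by its two acyloxy groups.

Step 10
Reactants: 14 (3R)-3-{2,4-bis[(1S)-camphanoyloxy]phenyl}-3,7-dihydroxy-6,8-diiodochroman-4-one; 15 tributyl(3-methylbut-2-en-1-yl)stannane (3 equiv)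
Product: 16 (3R)-3-{2,4-bis[(1S)-camphanoyloxy]phenyl}-3,7-dihydroxy-6,8-bis(3-methylbut-2-en-1-yl)chroman-4-one
Conditions: Pd(PPh3)4 (10 mol%), DMF, 90 °C
Reagents that add atoms: none
Why: Twofold Stille coupling under neutral conditions that tolerate the free phenol, the tertiary α-ketol and the aryl esters; the stannane is expected to deliver the linear 3-methylbut-2-enyl group because C–C bond formation occurs at the unsubstituted allyl terminus.

Step 11
Reactants: 16 (3R)-3-{2,4-bis[(1S)-camphanoyloxy]phenyl}-3,7-dihydroxy-6,8-bis(3-methylbut-2-en-1-yl)chroman-4-one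
Product: 17 (3R)-3-(2,4-dihydroxyphenyl)-3,7-dihydroxy-6,8-bis(3-methylbut-2-en-1-yl)chroman-4-one
Conditions: K2CO3, MeOH, argon, 0 °C to rt; aq. NH4Cl
Reagents that add atoms: none
Why: Carbonate-mediated transesterification cleaves both aryl esters (phenoxide leaving groups), while C3 is quaternary and cannot epimerise and the prenyl groups and the tertiary α-ketol should be unaffected by cold methanolic carbonate.

Compound list

1 | 4-bromo-3-methoxyphenol | COc1cc(O)ccc1Br | starting material
2 | (4-bromo-3-methoxyphenoxy)triisopropylsilane | COc1cc(O[Si](C(C)C)(C(C)C)C(C)C)ccc1Br | intermediate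
3 | trimethylsilylacetylene | C#C[Si](C)(C)C | starting material
4 | {[2-methoxy-4-(triisopropylsilyloxy)phenyl]ethynyl}trimethylsilane | COc1cc(O[Si](C(C)C)(C(C)C)C(C)C)ccc1C#C[Si](C)(C)C | intermediate
5 | (4-ethynyl-3-methoxyphenoxy)triisopropylsilane | COc1cc(O[Si](C(C)C)(C(C)C)C(C)C)ccc1C#C | intermediate
6 | 4-bromoresorcinol | Oc1ccc(Br)c(O)c1 | starting material
7 | (1S)-(−)-camphanic chloride, (1S,4R)-4,7,7-trimethyl-3-oxo-2-oxabicyclo[2.2.1]heptane-1-carbonyl chloride | O=C(Cl)[C@@]12CC[C@@](C)(C(=O)O1)C2(C)C | starting material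
8 | 4-bromo-1,3-phenylene bis[(1S)-camphanate] | Brc1ccc(OC(=O)[C@@]23CC[C@@](C)(C(=O)O2)C3(C)C)cc1OC(=O)[C@@]23CC[C@@](C)(C(=O)O2)C3(C)C | intermediate
9 | 4-{[2-methoxy-4-(triisopropylsilyloxy)phenyl]ethynyl}-1,3-phenylene bis[(1S)-camphanate] | COc1cc(O[Si](C(C)C)(C(C)C)C(C)C)ccc1C#Cc1ccc(OC(=O)[C@@]23CC[C@@](C)(C(=O)O2)C3(C)C)cc1OC(=O)[C@@]23CC[C@@](C)(C(=O)O2)C3(C)C | intermediate
10 | 1-[2-methoxy-4-(triisopropylsilyloxy)phenyl]-2-{2,4-bis[(1S)-camphanoyloxy]phenyl}ethane-1,2-dione (ortho-methoxy benzil, precursor of the key step) | COc1cc(O[Si](C(C)C)(C(C)C)C(C)C)ccc1C(=O)C(=O)c1ccc(OC(=O)[C@@]23CC[C@@](C)(C(=O)O2)C3(C)C)cc1OC(=O)[C@@]23CC[C@@](C)(C(=O)O2)C3(C)C | intermediate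
11 | triplet 1,6-biradical (C3 hydroxybenzyl radical, C2 aryloxymethyl radical) | [CH2]Oc1cc(O[Si](C(C)C)(C(C)C)C(C)C)ccc1C(=O)[C](O)c1ccc(OC(=O)[C@@]23CC[C@@](C)(C(=O)O2)C3(C)C)cc1OC(=O)[C@@]23CC[C@@](C)(C(=O)O2)C3(C)C | intermediate (not isolated)
12 | (3R)-3-{2,4-bis[(1S)-camphanoyloxy]phenyl}-3-hydroxy-7-(triisopropylsilyloxy)chroman-4-one | CC(C)[Si](C(C)C)(C(C)C)Oc1ccc2c(c1)OC[C@](O)(c1ccc(OC(=O)[C@@]34CC[C@@](C)(C(=O)O3)C4(C)C)cc1OC(=O)[C@@]34CC[C@@](C)(C(=O)O3)C4(C)C)C2=O | intermediate
13 | (3R)-3-{2,4-bis[(1S)-camphanoyloxy]phenyl}-3,7-dihydroxychroman-4-one | Oc1ccc2c(c1)OC[C@](O)(c1ccc(OC(=O)[C@@]34CC[C@@](C)(C(=O)O3)C4(C)C)cc1OC(=O)[C@@]34CC[C@@](C)(C(=O)O3)C4(C)C)C2=O | intermediate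
14 | (3R)-3-{2,4-bis[(1S)-camphanoyloxy]phenyl}-3,7-dihydroxy-6,8-diiodochroman-4-one | Oc1c(I)cc2c(c1I)OC[C@](O)(c1ccc(OC(=O)[C@@]34CC[C@@](C)(C(=O)O3)C4(C)C)cc1OC(=O)[C@@]34CC[C@@](C)(C(=O)O3)C4(C)C)C2=O | intermediate
15 | tributyl(3-methylbut-2-en-1-yl)stannane | CC(C)=CC[Sn](CCCC)(CCCC)CCCC | starting material
16 | (3R)-3-{2,4-bis[(1S)-camphanoyloxy]phenyl}-3,7-dihydroxy-6,8-bis(3-methylbut-2-en-1-yl)chroman-4-one | CC(C)=CCc1cc2c(c(CC=C(C)C)c1O)OC[C@](O)(c1ccc(OC(=O)[C@@]34CC[C@@](C)(C(=O)O3)C4(C)C)cc1OC(=O)[C@@]34CC[C@@](C)(C(=O)O3)C4(C)C)C2=O | intermediate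
17 | (3R)-3-(2,4-dihydroxyphenyl)-3,7-dihydroxy-6,8-bis(3-methylbut-2-en-1-yl)chroman-4-one (CNP0211715.1) | CC(C)=CCc1cc2c(c(CC=C(C)C)c1O)OC[C@](O)(c1ccc(O)cc1O)C2=O | target

Total step count: 11.

Longest linear sequence: 10 steps (1 → 2 → 4 → 5 → 9 → 10 → 12 → 13 → 14 → 16 → 17; step 4 is the side branch).

Steps most likely to fail

Step 7 (key step).
- What may go wrong: the camphanates may bias the biradical coupling weakly or toward the wrong face, the two C3 epimers may not separate, or hydrogen transfer to the C4 oxygen may divert material into five-membered ring closure.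
- Fallback (known chemistry, different bond construction): ring C is closed at C3–C4 by an enantioselective carbene-catalysed intramolecular crossed benzoin addition, a reaction class established for 3-substituted 3-hydroxychroman-4-ones. It sets out from 2 and 8 and returns to the route at 12.
- Ring A partner: bromine–lithium exchange on 2 (n-BuLi, THF, −78 °C) and quenching with DMF should give 2-methoxy-4-(triisopropylsilyloxy)benzaldehyde F1. Chelation-controlled cleavage of the methoxy group ortho to the formyl group (BCl3, CH2Cl2, −78 °C) should give 2-hydroxy-4-(triisopropylsilyloxy)benzaldehyde F2.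
- Ring B partner: Stille coupling of 8 with tributyl(1-ethoxyvinyl)stannane (Pd(PPh3)4, toluene, 100 °C) should give 4-(1-ethoxyvinyl)-1,3-phenylene bis[(1S)-camphanate] F3. NBS in aqueous THF at 0 °C should convert it into 4-(2-bromoacetyl)-1,3-phenylene bis[(1S)-camphanate] F4.
- Assembly: O-alkylation of F2 with F4 (K2CO3, acetone, rt) should give 2-(2-{2,4-bis[(1S)-camphanoyloxy]phenyl}-2-oxoethoxy)-4-(triisopropylsilyloxy)benzaldehyde F5.
- Ring closure: an aminoindanol-derived chiral triazolium salt with Et3N in toluene at rt should add the aldehyde carbon to the aryl ketone to give 12. The catalyst enantiomer is chosen for the 3R product, and the minor C3 epimer is a diastereomer removable by chromatography.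

Step 10.
- What may go wrong: allylic transposition during transfer of the prenyl group would place 1,1-dimethylallyl groups on C6 or C8; loss of iodine by reduction or a stalled second coupling would give inseparable mixtures.
- Fallback (the C5 unit is built as C3 plus metathesis): it sets out from 14 and returns at 16. Twofold Stille coupling of 14 with allyltributylstannane (Pd(PPh3)4, DMF, 90 °C), which has no regiochemical ambiguity, should give (3R)-6,8-diallyl-3-{2,4-bis[(1S)-camphanoyloxy]phenyl}-3,7-dihydroxychroman-4-one F6. Olefin cross-metathesis with excess 2-methylbut-2-ene (second-generation Grubbs catalyst, CH2Cl2, 40 °C) should turn both allyl groups into 3-methylbut-2-enyl groups and give 16.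

Step 5.
- What may go wrong: the ester on O2' may be lost under amine and copper acetylide, after which the phenoxide would attack the alkyne (benzofuran formation); the electron-rich alkyne may also undergo oxidative homocoupling.
- Fallback (amine-free and copper-free alkynylation by Stille coupling): it sets out from 5 and returns at 9. Deprotonation of 5 (n-BuLi, THF, −78 °C) and quenching with Bu3SnCl should give tributyl{[2-methoxy-4-(triisopropylsilyloxy)phenyl]ethynyl}stannane F7. Coupling with 8 under neutral conditions (Pd(PPh3)4, toluene, 90 °C) should give 9.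

Further compounds

F1 | step 7 | 2-methoxy-4-(triisopropylsilyloxy)benzaldehyde | COc1cc(O[Si](C(C)C)(C(C)C)C(C)C)ccc1C=O
F2 | step 7 | 2-hydroxy-4-(triisopropylsilyloxy)benzaldehyde | Oc1cc(O[Si](C(C)C)(C(C)C)C(C)C)ccc1C=O
F3 | step 7 | 4-(1-ethoxyvinyl)-1,3-phenylene bis[(1S)-camphanate] | CCOC(=C)c1ccc(OC(=O)[C@@]23CC[C@@](C)(C(=O)O2)C3(C)C)cc1OC(=O)[C@@]23CC[C@@](C)(C(=O)O2)C3(C)C
F4 | step 7 | 4-(2-bromoacetyl)-1,3-phenylene bis[(1S)-camphanate] | BrCC(=O)c1ccc(OC(=O)[C@@]23CC[C@@](C)(C(=O)O2)C3(C)C)cc1OC(=O)[C@@]23CC[C@@](C)(C(=O)O2)C3(C)C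
F5 | step 7 | 2-(2-{2,4-bis[(1S)-camphanoyloxy]phenyl}-2-oxoethoxy)-4-(triisopropylsilyloxy)benzaldehyde | O=Cc1ccc(O[Si](C(C)C)(C(C)C)C(C)C)cc1OCC(=O)c1ccc(OC(=O)[C@@]23CC[C@@](C)(C(=O)O2)C3(C)C)cc1OC(=O)[C@@]23CC[C@@](C)(C(=O)O2)C3(C)C
F6 | step 10 | (3R)-6,8-diallyl-3-{2,4-bis[(1S)-camphanoyloxy]phenyl}-3,7-dihydroxychroman-4-one | C=CCc1cc2c(c(CC=C)c1O)OC[C@](O)(c1ccc(OC(=O)[C@@]34CC[C@@](C)(C(=O)O3)C4(C)C)cc1OC(=O)[C@@]34CC[C@@](C)(C(=O)O3)C4(C)C)C2=O
F7 | step 5 | tributyl{[2-methoxy-4-(triisopropylsilyloxy)phenyl]ethynyl}stannane | CCCC[Sn](CCCC)(CCCC)C#Cc1ccc(O[Si](C(C)C)(C(C)C)C(C)C)cc1OC
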